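**Retrosynthetic overview**
1. Target ⇐ acid hydrolysis (γ-lactone, MOM, catechol acetonide) of the protected 3-O-caffeoyl-4-O-p-coumaroyl-1,5-quinide.
2. Quinide ⇐ ring contraction. A 4-hydroxy-5,6-diacyloxycycloheptane-1,2-dione closes to a transannular hemiketal, and a benzilic-type 1,2-shift then makes the cyclohexane, the lactone and C-1 in one event.
3. Dione ⇐ dihydroxylation and oxidation of a cycloheptene. Its three oxygens are told apart with a temporary boronate: the trans-OH is silylated, then the two esters go on one after the other.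
4. Cycloheptenetriol ⇐ RCM ⇐ two-directional asymmetric allylation of 2-O-benzylglycerol with allyl acetate. The two acids ⇐ Heck couplings of acrylic acid with protected 4-iodophenol and with brominated catechol acetonide.
5. Ring order: cycloheptene (RCM) → 8-oxabicyclo[3.2.1] hemiketal → cyclohexane plus γ-lactone (contraction) → lactone opened.

Assumption: (R)-Cl,MeO-BIPHEP is taken to give the (R,R)-diol, as it does with propane-1,3-diol (otherwise the (S)-ligand is used); quinic acid locants are IUPAC (O-3 cis and O-5 trans to O-4).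

**Step 1**
Reactants: 1 2-O-benzylglycerol [2-(benzyloxy)propane-1,3-diol]; 2 allyl acetate
Product: 3 (4R,6R)-5-(benzyloxy)nona-1,8-diene-4,6-diol
Conditions: [Ir(cod)Cl]2 (5 mol %), (R)-Cl,MeO-BIPHEP (10 mol %), 4-Cl-3-NO2-C6H3CO2H (20 mol %), Cs2CO3 (40 mol %), 2 (10 equiv), dioxane, 100 °C
Reagents that add atoms: none
Why: Krische iridium-catalysed transfer-hydrogenative carbonyl allylation run in two directions: each CH2OH is dehydrogenated to the aldehyde and allylated under catalyst control, which sets both carbinol centres as R, the central carbon is not stereogenic in the R,R-product so both mono-adducts converge, and the double addition raises the ee (the minor meso isomers are separable).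

**Step 2**
Reactants: 3 (4R,6R)-5-(benzyloxy)nona-1,8-diene-4,6-diol
Product: 4 (1R,3R)-2-(benzyloxy)cyclohept-5-ene-1,3-diol
Conditions: Grubbs II (3 mol %), CH2Cl2 (5 mM), 40 °C
Reagents that add atoms: none
Why: Ring-closing metathesis of two unhindered terminal alkenes to a seven-membered ring tolerates free hydroxyls and touches no stereocentre.

**Step 3**
Reactants: 4 (1R,3R)-2-(benzyloxy)cyclohept-5-ene-1,3-diol
Product: 5 (1R,3R)-cyclohept-5-ene-1,2,3-triol
Conditions: Na, NH3(l)/THF, −78 °C; NH4Cl
Reagents that add atoms: none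
Why: Dissolving-metal (Birch-type) cleavage of the benzyl ether leaves the isolated cis-alkene and both carbinol centres untouched, and the freed central OH is necessarily cis to one flanking OH and trans to the other.

**Step 4**
Reactants: 5 (1R,3R)-cyclohept-5-ene-1,2,3-triol
Product: 8 (1R,2R,3R)-3-(triethylsilyloxy)cyclohept-5-ene-1,2-diol (1,2-cis, 2,3-trans), via cis-diol phenylboronate 6 (not isolated), via silylated phenylboronate 7 (not isolated)
Conditions: PhB(OH)2 (1.05 equiv), toluene, Dean–Stark; TESCl, imidazole, CH2Cl2, 0 °C; pinacol, rt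
Reagents that add atoms: triethylsilyl chloride, CC[Si](Cl)(CC)CC; phenylboronic acid, OB(O)c1ccccc1 (stays only in 6 and 7)
Why: Temporary boronate protection: the five-membered phenylboronate forms on the only cis-1,2-diol, so silylation can reach only the hydroxyl trans to the central one, pinacol transesterification then frees the diol, and this choice fixes the central carbon as a stereocentre.

**Step 5**
Reactants: 9 2,2-dimethyl-1,3-benzodioxole (catechol acetonide)
Product: 10 5-bromo-2,2-dimethyl-1,3-benzodioxole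
Conditions: NBS (1.05 equiv), MeCN, 0 °C → rt
Reagents that add atoms: N-bromosuccinimide, O=C1CCC(=O)N1Br
Why: Electrophilic aromatic bromination goes para to a ring oxygen, the only unhindered activated position of the benzodioxole.

**Step 6**
Reactants: 10 5-bromo-2,2-dimethyl-1,3-benzodioxole; 11 acrylic acid
Product: 12 (E)-3-(2,2-dimethyl-1,3-benzodioxol-5-yl)acrylic acid (caffeic acid acetonide)
Conditions: Pd(OAc)2 (2 mol %), P(o-tol)3 (6 mol %), Et3N, DMF, 100 °C; citric acid work-up
Reagents that add atoms: none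
Why: The Mizoroki–Heck reaction gives the E-cinnamic acid through syn insertion and syn β-hydride elimination.

**Step 7**
Reactants: 8 (1R,2R,3R)-3-(triethylsilyloxy)cyclohept-5-ene-1,2-diol; 12 caffeic acid acetonide
Product: 13 (1R,2R,3R)-2-hydroxy-3-(triethylsilyloxy)cyclohept-5-en-1-yl (E)-3-(2,2-dimethyl-1,3-benzodioxol-5-yl)acrylate
Conditions: 12 (1.0 equiv), DCC, DMAP (10 mol %), CH2Cl2, −20 → 0 °C
Reagents that add atoms: none
Why: Steglich esterification under steric control: the C1 hydroxyl next to a CH2 reacts before the C2 hydroxyl next to the OTES-bearing carbon, and configuration is kept because only O–H bonds react.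

**Step 8**
Reactants: 14 1-iodo-4-(methoxymethoxy)benzene; 11 acrylic acid
Product: 15 (E)-3-[4-(methoxymethoxy)phenyl]acrylic acid (O-MOM-p-coumaric acid)
Conditions: Pd(OAc)2 (2 mol %), P(o-tol)3 (6 mol %), Et3N, MeCN, 80 °C; citric acid work-up
Reagents that add atoms: none
Why: The Mizoroki–Heck reaction of the aryl iodide is E-selective, and the MOM ether is stable to amine base and to a mild acid wash.

**Step 9**
Reactants: 13 mono-ester; 15 O-MOM-p-coumaric acid
Product: 16 (1R,2R,3R)-1-{[(E)-3-(2,2-dimethyl-1,3-benzodioxol-5-yl)acryloyl]oxy}-3-(triethylsilyloxy)cyclohept-5-en-2-yl (E)-3-[4-(methoxymethoxy)phenyl]acrylate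
Conditions: 15 (2 equiv), DCC, DMAP (0.5 equiv), CH2Cl2, rt
Reagents that add atoms: none
Why: Steglich esterification of the only free hydroxyl with excess acid leaves all C–O bonds intact, and fast acylation at high DMAP loading outruns 1,2-acyl migration.

**Step 10**
Reactants: 16 mixed diester
Product: 17 (4R,5R,6R)-6-(caffeoyl acetonide)oxy-5-(O-MOM-coumaroyl)oxy-4-(triethylsilyloxy)cycloheptane-1,2-diol (cis-diol, both facial isomers)
Conditions: K2OsO4·2H2O (2 mol %), NMO (1.1 equiv), acetone/H2O 8:1, 0 °C, stopped when 16 is consumed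
Reagents that add atoms: N-methylmorpholine N-oxide, C[N+]1([O-])CCOCC1; water, O (both oxygens are passed on through OsO4)
Why: In the Upjohn dihydroxylation electrophilic OsO4 takes the isolated cis-alkene well before the two ester-conjugated cinnamate alkenes, and the two new centres (cis, either face) are erased in the next step.

**Step 11**
Reactants: 17 cis-diol
Product: 18 (4R,5R,6R)-6-(caffeoyl acetonide)oxy-5-(O-MOM-coumaroyl)oxy-4-(triethylsilyloxy)cycloheptane-1,2-dione
Conditions: IBX (4 equiv), DMSO, rt; aqueous work-up, used crude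
Reagents that add atoms: none
Why: IBX oxidises 1,2-diols to 1,2-diketones without C–C cleavage and without base, which spares the β-acyloxy and β-silyloxy groups from E1cB loss and leaves the protected phenols alone.

**Step 12**
Reactants: 18 cycloheptane-1,2-dione
Product: 21 3-O-(caffeoyl acetonide)-4-O-(O-MOM-p-coumaroyl)-1,5-quinide (γ-lactone of the quinic acid diester, free 1-OH), via 4-hydroxy-1,2-dione 19 (not isolated), via bridged hemiketal 20 (not isolated)
Conditions: Sc(OTf)3 (10 mol %), H2O (5 equiv), MeCN, 0 °C → rt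
Reagents that add atoms: none
Why: Proposed new method: a Lewis-acid-catalysed transannular benzilic lactone rearrangement, in which Sc(OTf)3/H2O removes the TES group, the freed C4–OH adds across the ring to the C1 carbonyl (five-membered closure to the 8-oxabicyclo[3.2.1] hemiketal 20, which also removes the carbonyl that is β to the caffeate), and Sc(III) bound to the C2 ketone and the hemiketal OH lets the doubly oxygen-stabilised C1 push its C1–C7 bond, held nearly parallel to the C2=O π* orbital by the bicycle, onto C2, so that the seven-membered ring contracts to the cyclohexane, C1 ends as the γ-lactone carbonyl, and the new tertiary carbinol centre (quinide C-1) can only form with its carboxyl carbon cis to O-5 because the oxygen bridge stays closed during the shift; the closest known reaction types are the benzilic ester rearrangement (alkoxide-induced or Cu(II)-catalysed) and Lewis-acid-catalysed α-ketol rearrangements, neither shown with a transannular hemiketal as internal nucleophile or for a lactone-forming ring contraction.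

**Step 13**
Reactants: 21 protected quinide diester
Product: 23 3-O-caffeoyl-4-O-p-coumaroylquinic acid (target), via 3-O-caffeoyl-4-O-p-coumaroyl-1,5-quinide 22 (not isolated)
Conditions: TFA/H2O 9:1, 0 °C → rt, 1 h; then diluted with H2O/THF to ca. 20 % TFA, 40 °C, 24 h; prep-HPLC
Reagents that add atoms: water, O
Why: Acid hydrolysis first cleaves the MOM ether and the catechol acetonide and then opens the strained γ-lactone, while the cinnamate esters survive, the base-induced acyl migration typical of acylquinic acids is avoided, and no stereocentre is touched.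

**Compound list**
1 | 2-O-benzylglycerol | OCC(CO)OCc1ccccc1 | starting material
2 | allyl acetate | C=CCOC(C)=O | starting material
3 | (4R,6R)-5-(benzyloxy)nona-1,8-diene-4,6-diol | C=CC[C@@H](O)C(OCc1ccccc1)[C@H](O)CC=C | intermediate
4 | (1R,3R)-2-(benzyloxy)cyclohept-5-ene-1,3-diol | c1ccccc1COC1[C@H](O)CC=CC[C@H]1O | intermediate
5 | (1R,3R)-cyclohept-5-ene-1,2,3-triol | OC1[C@H](O)CC=CC[C@H]1O | intermediate
6 | phenylboronate of the cis-1,2-diol of 5 (trans-OH free) | c1ccccc1B2O[C@H]3[C@H](O)CC=CC[C@H]3O2 | intermediate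
7 | TES ether of 6 | c1ccccc1B2O[C@H]3[C@H](O[Si](CC)(CC)CC)CC=CC[C@H]3O2 | intermediate
8 | (1R,2R,3R)-3-(triethylsilyloxy)cyclohept-5-ene-1,2-diol | O[C@H]1[C@H](O[Si](CC)(CC)CC)CC=CC[C@H]1O | intermediate
9 | 2,2-dimethyl-1,3-benzodioxole | CC1(C)Oc2ccccc2O1 | starting material
10 | 5-bromo-2,2-dimethyl-1,3-benzodioxole | Brc1ccc2OC(C)(C)Oc2c1 | intermediate
11 | acrylic acid | C=CC(=O)O | starting material
12 | (E)-3-(2,2-dimethyl-1,3-benzodioxol-5-yl)acrylic acid | OC(=O)/C=C/c1ccc2OC(C)(C)Oc2c1 | intermediate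
13 | C1 caffeate (acetonide) of 8, free 2-OH | O[C@H]1[C@H](O[Si](CC)(CC)CC)CC=CC[C@H]1OC(=O)/C=C/c1ccc2OC(C)(C)Oc2c1 | intermediate
14 | 1-iodo-4-(methoxymethoxy)benzene | COCOc1ccc(I)cc1 | starting material
15 | (E)-3-[4-(methoxymethoxy)phenyl]acrylic acid | COCOc1ccc(/C=C/C(=O)O)cc1 | intermediate
16 | mixed diester of the cycloheptene (1-caffeate, 2-coumarate, 3-OTES) | O=C(/C=C/c1ccc(OCOC)cc1)O[C@H]1[C@H](O[Si](CC)(CC)CC)CC=CC[C@H]1OC(=O)/C=C/c1ccc2OC(C)(C)Oc2c1 | intermediate
17 | cycloheptane-1,2-diol (cis, both faces; C1/C2 left open) | O=C(/C=C/c1ccc(OCOC)cc1)O[C@H]1[C@H](O[Si](CC)(CC)CC)CC(O)C(O)C[C@H]1OC(=O)/C=C/c1ccc2OC(C)(C)Oc2c1 | intermediate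
18 | (4R,5R,6R)-cycloheptane-1,2-dione, 4-OTES | O=C(/C=C/c1ccc(OCOC)cc1)O[C@H]1[C@H](O[Si](CC)(CC)CC)CC(=O)C(=O)C[C@H]1OC(=O)/C=C/c1ccc2OC(C)(C)Oc2c1 | intermediate
19 | (4R,5S,6R)-4-hydroxycycloheptane-1,2-dione diester | O=C(/C=C/c1ccc(OCOC)cc1)O[C@H]1[C@H](O)CC(=O)C(=O)C[C@H]1OC(=O)/C=C/c1ccc2OC(C)(C)Oc2c1 | intermediate
20 | 1-hydroxy-7-oxo-8-oxabicyclo[3.2.1]octane-3,4-diyl diester (3-caffeate, 4-coumarate) | O=C(/C=C/c1ccc(OCOC)cc1)O[C@H]1[C@H]2CC(=O)[C@](O)(O2)C[C@H]1OC(=O)/C=C/c1ccc2OC(C)(C)Oc2c1 | intermediate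
21 | 3-O-(caffeoyl acetonide)-4-O-(O-MOM-p-coumaroyl)-1,5-quinide | O=C(/C=C/c1ccc(OCOC)cc1)O[C@H]1[C@H]2C[C@](O)(C(=O)O2)C[C@H]1OC(=O)/C=C/c1ccc2OC(C)(C)Oc2c1 | intermediate
22 | 3-O-caffeoyl-4-O-p-coumaroyl-1,5-quinide | O=C(/C=C/c1ccc(O)cc1)O[C@H]1[C@H]2C[C@](O)(C(=O)O2)C[C@H]1OC(=O)/C=C/c1ccc(O)c(O)c1 | intermediate
23 | (1R,3R,4S,5R)-3-(caffeoyloxy)-1,5-dihydroxy-4-(p-coumaroyloxy)cyclohexane-1-carboxylic acid | O=C(/C=C/c1ccc(O)cc1)O[C@H]1[C@H](O)C[C@](O)(C(=O)O)C[C@H]1OC(=O)/C=C/c1ccc(O)c(O)c1 | target

**Step count**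
Total: 13 steps. Longest linear sequence: 10 steps (1, 2, 3, 4, 7, 9, 10, 11, 12, 13).

**Three steps most likely to fail**

Step 12, the proposed ring contraction. The crude dione may enolise and lose caffeate before the hemiketal closes, or the hemiketal may not shift under such mild Lewis acid. The fallback uses known chemistry and moves the contraction ahead of the acylations.
- It sets out from 8. 2,2-Dimethoxypropane/PPTS gives the 1,2-acetonide F1.
- Upjohn dihydroxylation gives the cis-diol F2, and Swern oxidation gives the acetonide dione F3.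
- The classical hydroxide benzilic acid rearrangement (aq KOH, dioxane, rt) contracts the ring to the C-1-epimeric hydroxy acids F4.
- TsOH in acetone/2,2-dimethoxypropane removes the TES group. It lactonises only the epimer whose carboxyl is cis to O-5, giving 3,4-O-isopropylidene-1,5-quinide F5. The other epimer is washed out as the free acid.
- Aqueous TFA gives 1,5-quinide F6.
- 12/DCC/DMAP at −20 °C acylates the equatorial 3-OH to the 3-O-acylquinide F7.
- 15/DCC/DMAP acylates the secondary 4-OH in preference to the tertiary 1-OH. The route is rejoined at 21.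

Step 10, chemoselective dihydroxylation. One of the two cinnamate alkenes may be attacked as well. The fallback changes to an oxidant that electron-poor alkenes do not accept.
- It sets out from 16. mCPBA/NaHCO3 (CH2Cl2, 0 °C) gives the ring epoxide F8.
- Neutral hydrolysis ((salen)Co(III) catalyst, H2O/THF) gives the trans-diol F9.
- IBX as in step 11 oxidises F9 to the same dione. The route is rejoined at 18.

Step 9, acylation of the hindered central hydroxyl. It may be slow enough for the caffeate to migrate from O-1 to O-2 and scramble the esters. The fallback builds the coumarate on the ring.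
- It sets out from 13. The small acryloyl chloride (iPr2NEt, CH2Cl2, −20 °C) gives the 2-O-acrylate F10.
- A Heck reaction with 14 (Pd(OAc)2, P(o-tol)3, Et3N, MeCN, 60 °C) takes place at the terminal acrylate only. The route is rejoined at 16.

**Further compounds**
F1 | step 12 | 1,2-O-isopropylidene derivative of 8 (3-OTES) | CC1(C)O[C@H]2[C@H](O[Si](CC)(CC)CC)CC=CC[C@H]2O1
F2 | step 12 | cis-diol from F1 (both faces) | CC1(C)O[C@H]2[C@H](O[Si](CC)(CC)CC)CC(O)C(O)C[C@H]2O1
F3 | step 12 | 5,6-O-isopropylidene-4-(triethylsilyloxy)cycloheptane-1,2-dione | CC1(C)O[C@H]2[C@H](O[Si](CC)(CC)CC)CC(=O)C(=O)C[C@H]2O1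
F4 | step 12 | 3,4-O-isopropylidene-5-O-TES-quinic acid and its C-1 epimer | CC1(C)O[C@H]2[C@H](O[Si](CC)(CC)CC)CC(O)(C(=O)O)C[C@H]2O1
F5 | step 12 | 3,4-O-isopropylidene-1,5-quinide | CC1(C)O[C@H]2[C@H]3C[C@](O)(C(=O)O3)C[C@H]2O1
F6 | step 12 | 1,5-quinide | O[C@H]1[C@H]2C[C@](O)(C(=O)O2)C[C@H]1O
F7 | step 12 | 3-O-(caffeoyl acetonide)-1,5-quinide | O[C@H]1[C@H]2C[C@](O)(C(=O)O2)C[C@H]1OC(=O)/C=C/c1ccc2OC(C)(C)Oc2c1
F8 | step 10 | ring epoxide of 16 (both faces) | O=C(/C=C/c1ccc(OCOC)cc1)O[C@H]1[C@H](O[Si](CC)(CC)CC)CC2OC2C[C@H]1OC(=O)/C=C/c1ccc2OC(C)(C)Oc2c1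
F9 | step 10 | trans-1,2-diol (one of the two trans isomers shown) | O=C(/C=C/c1ccc(OCOC)cc1)O[C@H]1[C@H](O[Si](CC)(CC)CC)C[C@H](O)[C@@H](O)C[C@H]1OC(=O)/C=C/c1ccc2OC(C)(C)Oc2c1
F10 | step 9 | 2-O-acrylate of 13 | C=CC(=O)O[C@H]1[C@H](O[Si](CC)(CC)CC)CC=CC[C@H]1OC(=O)/C=C/c1ccc2OC(C)(C)Oc2c1
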